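The easy step was to ask what happens at either end. Starting material and reagent pass through the catalyst to give product. With plenty of reagent I expected the rate to follow the starting material, with plenty of starting material to follow the reagent, and the two waits to add.

in all of them: free catalyst 7.2 mM
- Monday's: starting material 0.40 M; reagent 0.80 M; run made earlier
- Thursday's: starting material 0.20 M; reagent 0.80 M; run made earlier
- Tuesday's: starting material 0.30 M; reagent 0.80 M; run made earlier
- Friday's: starting material 0.40 M; reagent 1.6 M; run made earlier
- green: starting material 0.40 M; reagent 0.800 M; one stirred flow tank at steady state, fed with the mixture as stated, mean residence time 25 min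
- amber: starting material 0.40 M; reagent 0.800 M (fed, over 25.0 min); a stirred flask in which reagent is dosed at a steady rate over 25.0 min without added volume, worked up at 25 min; time 25 min
- teal: starting material 0.40 M (fed, over 25.0 min); reagent 0.800 M; a stirred flask in which starting material is dosed at a steady rate over 25.0 min without added volume, worked up at 25 min; time 25 min
- red: starting material 0.40 M; reagent 0.800 M; a closed flask charged with all of it at once and left for 25 min; time 25 min

- Monday's (time / min: product / %): 3.00: 6.1; 6.00: 11.9; 10.0: 19.8; 12.0: 22.8; 15.0: 27.6
- Thursday's (time / min: product / %): 2.50: 5.9; 5.00: 13.3; 8.00: 21.0; 15.0: 35.7; 30.0: 60.2
- Tuesday's (time / min: product / %): 6.00: 13.5; 12.0: 26.3; 20.0: 40.5; 25.0: 47.0; 30.0: 53.9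
- Friday's (time / min: product / %): 2.50: 6.2; 5.00: 13.2; 8.00: 19.7; 15.0: 35.0; 30.0: 58.1

(each reading ± 0.5 percentage points)

- the stated concentrations are those of everything mixed, before any reaction; amounts are the same in each set-up
- the feed brings no volume worth counting
- the earlier runs were made in a closed, stirred flask
- a reading or a percentage of product counts all its forms, free or not

- the set-up with the highest amount of product at the outlet or at the end, in percent of the starting material put in ("none" if the first two lie within 2 percentage points) (green / amber / teal / red / none)
- amount of product at the outlet or at the end, in percent of the starting material put in, green
- amount of product at the outlet or at the end, in percent of the starting material put in, amber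
- amount of product at the outlet or at the end, in percent of the starting material put in, teal
- amount of product at the outlet or at the end, in percent of the starting material put in, red

Joined, rate = k·A·B/(A + b·B), with A the starting material and B the reagent. With reagent taken as used one for one, a closed flask then obeys ln(B at start/B now) + b·ln(A at start/A now) = k·t. From Monday's and Thursday's last readings I read b = 0.486 and k = 0.0204 min⁻¹. For red I folded these into the clock number N = k·t = 0.509, the value the left side must reach by work-up. As a test, the last readings of Tuesday's and Friday's, both unused, reached 0.602 and 0.580, where the clock said 0.611.

Solving for red, a first pass gave 40.3% and one correction 42.6%. With reagent at half its charge and starting material at its whole charge, as amber stands midway if nothing has reacted, the joined rate runs slower than red's start, at 66.4% of that pace. The mirror case for teal also runs slower than red's start, at 67.0% of it, and green works at outlet concentrations throughout, so I put red first.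

The forecast also chose red, with green 37%, amber 29%, teal 27.5% and red 43%, holding that “Batch wins because nothing is starved”.

The flasks gave green 34.6%, amber 28.3%, teal 27.6% and red 42.8%, and red's yield puts the left side at 0.512 against N of 0.509. In red, catalyst intermediate B went on to free catalyst and product with a half-life of 0.59 s at 10.8 min, far shorter than the 0.30 min of catalyst intermediate A against charged starting material. At 25.0 min red's catalyst stood as 54.5% catalyst intermediate A, 35.1% free catalyst, 9.31% idle complex, 1.03% catalyst intermediate B and 0.109% resting dimer, a resting state shared mainly between the first two.

    free catalyst + product ⇌ idle complex (K = 15.0 M⁻¹, k = 0.110 M⁻¹ min⁻¹)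
    reagent + free catalyst → catalyst intermediate A (k = 3.30 M⁻¹ min⁻¹)
    catalyst intermediate B → free catalyst + product (k = 70.0 min⁻¹)
    2 catalyst intermediate B ⇌ resting dimer, settled at all times (K = 710 M⁻¹)
    starting material + catalyst intermediate A → catalyst intermediate B (k = 5.80 M⁻¹ min⁻¹)

For the flask of red with 1.4 M of reagent and the same time, N stays 0.509: a first pass gave 48.3%, the correction 51.4%. That neighbour flask gave 50.9%.

The data were generated by integration on assumed constants; scatter was added.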